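**Retrosynthetic overview**
1. The depside ester C–O bond is cut to give the ring A acid 10 (divaricatinic acid) and the ring B phenol 13. Ring B carries its carboxyl as an aldehyde, which is oxidised in the last step.
2. The ring A carboxyl comes from a formyl group (Vilsmeier, then chelation-controlled O-demethylation, then chlorite oxidation) on 1,3-dimethoxy-5-propylbenzene 5.
3. Key C–C bond: the aryl–CH2 bond of the propyl chain. Propanal, as its N–H hydrazone, acts as a propyl carbanion equivalent (carbonyl umpolung) and is coupled with aryl bromide 1, joining two carbons that are both normally electrophilic.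
4. Ring B comes from olivetol by one formylation.
5. No ring is constructed. Both benzene rings are bought intact; ring A is elaborated first, then ring B, then they are joined.

Assumption: the target has no stereocentre (it is achiral), so no stereocontrol is needed and the SMILES is taken as drawn.

**Route**

Step 1
Reactants: 1 1-bromo-3,5-dimethoxybenzene; 2 propanal; 3 hydrazine monohydrate
Product: 5 1,3-dimethoxy-5-propylbenzene, via propanal hydrazone 4 (not isolated)
Conditions: 2 (3 equiv), 3 (3 equiv), THF, rt, 1 h; then 1, Ni(cod)2 (10 mol%), PMe3 (20 mol%), DBU, K3PO4, 4 Å MS, THF, 60 °C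
Reagents that add atoms: none
Why: Condensation gives the N–H hydrazone 4, whose deprotonated form behaves as a propyl carbanion equivalent (carbonyl umpolung with Wolff–Kishner-type loss of N2) and is captured by the aryl–nickel species formed by oxidative addition of 1 to zerovalent nickel, so the normally electrophilic aldehyde carbon is joined to the normally electrophilic aryl carbon (nickel-catalysed denitrogenative hydrazone–aryl halide cross-coupling); no stereocentre is formed.

Step 2
Reactants: 5 1,3-dimethoxy-5-propylbenzene
Product: 7 2,4-dimethoxy-6-propylbenzaldehyde, via aryl iminium chloride 6 (not isolated)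
Conditions: POCl3, DMF, 0 → 70 °C; then ice-water
Reagents that add atoms: N,N-dimethylformamide, CN(C)C=O; water, O
Why: Vilsmeier–Haack formylation attacks the position para to one methoxy group and ortho to the other (next to the propyl group), the usual site for 5-alkylresorcinol dimethyl ethers, and the iminium salt 6 hydrolyses on work-up.

Step 3
Reactants: 7 2,4-dimethoxy-6-propylbenzaldehyde
Product: 9 2-hydroxy-4-methoxy-6-propylbenzaldehyde, via aryloxydichloroborane 8 (not isolated)
Conditions: BCl3 (1.2 equiv), CH2Cl2, −78 → 0 °C; then H2O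
Reagents that add atoms: none
Why: BCl3 bridges the aldehyde oxygen and the ortho methoxy oxygen in a six-membered chelate, so only that ether is cleaved and the para methoxy group stays (chelation-directed Lewis acid demethylation).

Step 4
Reactants: 9 2-hydroxy-4-methoxy-6-propylbenzaldehyde
Product: 10 2-hydroxy-4-methoxy-6-propylbenzoic acid (divaricatinic acid)
Conditions: NaClO2, NH2SO3H, dioxane/H2O, 0 °C → rt
Reagents that add atoms: sodium chlorite, [Na+].[O-]Cl=O
Why: Lindgren–Pinnick chlorite oxidation converts the aldehyde to the acid under mild acidic conditions while sulfamic acid traps HOCl before it can chlorinate the electron-rich ring.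

Step 5
Reactants: 11 olivetol (5-pentylbenzene-1,3-diol)
Product: 13 2,4-dihydroxy-6-pentylbenzaldehyde, via aryl iminium chloride 12 (not isolated)
Conditions: POCl3, DMF, 0 °C → rt; then H2O, 50 °C
Reagents that add atoms: N,N-dimethylformamide, CN(C)C=O; water, O
Why: Vilsmeier–Haack formylation of the resorcinol occurs para to one hydroxyl and ortho to the other (next to the pentyl chain), giving the 2,4-dihydroxy-6-pentyl pattern after hydrolysis of iminium salt 12.

Step 6
Reactants: 10 2-hydroxy-4-methoxy-6-propylbenzoic acid; 13 2,4-dihydroxy-6-pentylbenzaldehyde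
Product: 15 4-formyl-3-hydroxy-5-pentylphenyl 2-hydroxy-4-methoxy-6-propylbenzoate, via mixed trifluoroacetic anhydride 14 (not isolated)
Conditions: (CF3CO)2O, toluene, rt
Reagents that add atoms: none
Why: Trifluoroacetic anhydride turns the salicylic acid into mixed anhydride 14, which acylates the free para hydroxyl of 13 in preference to the ortho hydroxyl that is hydrogen-bonded to the aldehyde (mixed-anhydride esterification, the standard depside coupling).

Step 7
Reactants: 15 4-formyl-3-hydroxy-5-pentylphenyl 2-hydroxy-4-methoxy-6-propylbenzoate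
Product: 16 stenosporic acid (2-hydroxy-4-[(2-hydroxy-4-methoxy-6-propylbenzoyl)oxy]-6-pentylbenzoic acid)
Conditions: NaClO2, NH2SO3H, THF/H2O, 0 °C → rt
Reagents that add atoms: sodium chlorite, [Na+].[O-]Cl=O
Why: Lindgren–Pinnick oxidation takes the salicylaldehyde to the salicylic acid at 0–20 °C without cleaving the aryl ester, sulfamic acid again scavenging HOCl; the molecule has no stereocentre at any stage.

**Compound list**
1 | 1-bromo-3,5-dimethoxybenzene | COc1cc(Br)cc(OC)c1 | starting material
2 | propanal | CCC=O | starting material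
3 | hydrazine monohydrate | NN.O | starting material
4 | propanal hydrazone (propylidenehydrazine) | CCC=NN | intermediate
5 | 1,3-dimethoxy-5-propylbenzene | CCCc1cc(OC)cc(OC)c1 | intermediate
6 | N-(2,4-dimethoxy-6-propylbenzylidene)-N-methylmethanaminium chloride | CCCc1cc(OC)cc(OC)c1C=[N+](C)C.[Cl-] | intermediate
7 | 2,4-dimethoxy-6-propylbenzaldehyde | CCCc1cc(OC)cc(OC)c1C=O | intermediate
8 | dichloro(2-formyl-5-methoxy-3-propylphenoxy)borane | CCCc1cc(OC)cc(OB(Cl)Cl)c1C=O | intermediate
9 | 2-hydroxy-4-methoxy-6-propylbenzaldehyde | CCCc1cc(OC)cc(O)c1C=O | intermediate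
10 | 2-hydroxy-4-methoxy-6-propylbenzoic acid (divaricatinic acid) | CCCc1cc(OC)cc(O)c1C(=O)O | intermediate
11 | olivetol (5-pentylbenzene-1,3-diol) | CCCCCc1cc(O)cc(O)c1 | starting material
12 | N-(2,4-dihydroxy-6-pentylbenzylidene)-N-methylmethanaminium chloride | CCCCCc1cc(O)cc(O)c1C=[N+](C)C.[Cl-] | intermediate
13 | 2,4-dihydroxy-6-pentylbenzaldehyde | CCCCCc1cc(O)cc(O)c1C=O | intermediate
14 | 2-hydroxy-4-methoxy-6-propylbenzoic trifluoroacetic anhydride | CCCc1cc(OC)cc(O)c1C(=O)OC(=O)C(F)(F)F | intermediate
15 | 4-formyl-3-hydroxy-5-pentylphenyl 2-hydroxy-4-methoxy-6-propylbenzoate | CCCCCc1cc(OC(=O)c2c(O)cc(OC)cc2CCC)cc(O)c1C=O | intermediate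
16 | stenosporic acid (2-hydroxy-4-[(2-hydroxy-4-methoxy-6-propylbenzoyl)oxy]-6-pentylbenzoic acid) | CCCCCc1cc(OC(=O)c2c(O)cc(OC)cc2CCC)cc(O)c1C(=O)O | target

**Totals**
Total step count: 7. Longest linear sequence: 6 (steps 1, 2, 3, 4, 6, 7); step 5 is a one-step side branch.

**Three steps most likely to fail, with fallbacks**

Step 1. The aliphatic hydrazone can form the azine, undergo plain Wolff–Kishner reduction to propane, or lose the propyl group by β-hydride elimination at nickel. The fallback keeps the reversed polarity but places it on the aryl carbon. It sets out from 1: bromine–lithium exchange (n-BuLi, THF, −78 °C) and a DMF quench give 3,5-dimethoxybenzaldehyde F1. Propane-1,3-dithiol with BF3·OEt2 in CH2Cl2 gives 2-(3,5-dimethoxyphenyl)-1,3-dithiane F2. Deprotonation with n-BuLi and alkylation with iodoethane (Corey–Seebach acyl anion alkylation) give 2-(3,5-dimethoxyphenyl)-2-ethyl-1,3-dithiane F3. Raney Ni in refluxing EtOH removes the sulfur, and the route is rejoined at 5.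

Step 6. The free salicylic acid 10 may self-condense or react sluggishly as its mixed anhydride, and double acylation of 13 is possible. The fallback replaces in-situ activation of a free hydroxy acid with a fully O-methylated acid chloride and moves the demethylation to the depside stage. It sets out from 7 (and so also bypasses steps 3 and 4): chlorite oxidation (NaClO2, NH2SO3H) gives 2,4-dimethoxy-6-propylbenzoic acid F4. (COCl)2 with catalytic DMF in CH2Cl2 gives 2,4-dimethoxy-6-propylbenzoyl chloride F5. Acylation of 13 (pyridine, catalytic DMAP, CH2Cl2, 0 °C → rt) at its free para hydroxyl gives 4-formyl-3-hydroxy-5-pentylphenyl 2,4-dimethoxy-6-propylbenzoate F6. BCl3 (2.5 equiv, CH2Cl2, −78 → 0 °C) then cleaves only the methoxy group ortho to the ester carbonyl, and the route is rejoined at 15.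

Step 7. The strongly hydrogen-bonded aldehyde may oxidise slowly, and ring chlorination or ester hydrolysis could compete. The fallback carries the ring B carboxyl as a benzyl ester instead of an aldehyde. It sets out from 11 (and uses 10): carboxylation with MeOMgOCO2Me in DMF at 120 °C gives 2,4-dihydroxy-6-pentylbenzoic acid F7. BnBr with KHCO3 in DMF gives benzyl 2,4-dihydroxy-6-pentylbenzoate F8. Coupling with 10 by (CF3CO)2O in toluene gives benzyl stenosporate F9. Hydrogenolysis (H2, 10% Pd/C, EtOAc, rt) rejoins the route at 16.

**Further compounds**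
F1 | step 1 | 3,5-dimethoxybenzaldehyde | COc1cc(C=O)cc(OC)c1
F2 | step 1 | 2-(3,5-dimethoxyphenyl)-1,3-dithiane | COc1cc(cc(OC)c1)C1SCCCS1
F3 | step 1 | 2-(3,5-dimethoxyphenyl)-2-ethyl-1,3-dithiane | CCC1(SCCCS1)c1cc(OC)cc(OC)c1
F4 | step 6 | 2,4-dimethoxy-6-propylbenzoic acid | CCCc1cc(OC)cc(OC)c1C(=O)O
F5 | step 6 | 2,4-dimethoxy-6-propylbenzoyl chloride | CCCc1cc(OC)cc(OC)c1C(Cl)=O
F6 | step 6 | 4-formyl-3-hydroxy-5-pentylphenyl 2,4-dimethoxy-6-propylbenzoate | CCCCCc1cc(OC(=O)c2c(OC)cc(OC)cc2CCC)cc(O)c1C=O
F7 | step 7 | 2,4-dihydroxy-6-pentylbenzoic acid | CCCCCc1cc(O)cc(O)c1C(=O)O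
F8 | step 7 | benzyl 2,4-dihydroxy-6-pentylbenzoate | CCCCCc1cc(O)cc(O)c1C(=O)OCc1ccccc1
F9 | step 7 | benzyl stenosporate (benzyl 2-hydroxy-4-[(2-hydroxy-4-methoxy-6-propylbenzoyl)oxy]-6-pentylbenzoate) | CCCCCc1cc(OC(=O)c2c(O)cc(OC)cc2CCC)cc(O)c1C(=O)OCc1ccccc1
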